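Readings and results are calculated for an exercise; scatter was added.

What is left of G is the first thing I read, and I read it against D: the tie, G equal to D, is the zero of my scale, and I ask on which side of it a flask ends.

| flask | G | X | remark | time |
|---|---|---|---|---|
| ochre | 0.96 M | 1.5 M | run made earlier |  |
| red | 0.96 M | 2.8 M | run made earlier |  |
| beta | 0.96 M | 2.30 M |  | 6.0 h |
| gamma | 0.96 M | 1.10 M |  | 6.0 h |

| run | time / h | D / % | G / % | Q / % | E / % |
|---|---|---|---|---|---|
| ochre | 0.500 | 11 | 89 | 4 | 1 |
| ochre | 0.833 | 12 | 85 | 0 | 2 |
| ochre | 1.33 | 21 | 74 | 0 | 1 |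
| ochre | 2.00 | 30 | 68 | 3 | 0 |
| ochre | 4.00 | 44 | 53 | 0 | 1 |
| ochre | 6.00 | 51 | 43 | 0 | 6 |
| red | 0.500 | 15 | 82 | 0 | 0 |
| red | 0.833 | 26 | 73 | 0 | 0 |
| red | 1.33 | 36 | 63 | 0 | 4 |
| red | 2.00 | 47 | 48 | 1 | 3 |
| red | 4.00 | 57 | 29 | 3 | 10 |
| red | 6.00 | 58 | 21 | 6 | 12 |

(standard deviation of a reading: 1.5 percentage points)

- which of these there is most of at the end, counted by the G in it, beta (E / D / Q / G)
- which of these there is most of at the end, counted by the G in it, gamma (E / D / Q / G)
- final amount of the leader among these, as a percentage of the G charged, in beta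
- final amount of the leader among these, as a percentage of the G charged, in gamma

I take the end as 6.0 h and turn the settings one at a time. By hand, more time should move G towards the tie, and it does: ochre has G ahead, 53% to 44%, at 4.00 h, and D ahead, 51% to 43%, at 6.00 h. By hand, more X should act like more time, and it does: at 6.00 h, red holds less G than ochre, 21% to 43%. So I try the dose, cX as charged times hours. Neither run moves the G charge, so the dose leaves it out.

On a straight line between the readings either side, ochre's readings put the tie at a dose of 7.59 M·h. This is the tie dose, the dose at which D draws level with G, for the G charge of these runs. Red's readings put it at 5.79 M·h, which is lower, so in these two runs the lower cX goes with the higher tie dose.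

Beta gets 13.8 M·h, beyond both tie doses, so I say D leads. Red passes that dose between readings of 57% and 58%, and I put beta's D there. Gamma gets 6.60 M·h, short of ochre's tie dose, with less X than ochre, so I say G leads, at 51.0% on ochre's line.

The forecast gives D at 56% in beta and G at 53% in gamma, the gamma figure above mine, holding that “the first step is first order in X”.

The flasks give D at 56.7% in beta and G at 53.2% in gamma.

    G + X ⇌ J + D (K = 2.60, k = 0.00238 L mol⁻¹ min⁻¹)
    D + X ⇌ J + E (K = 1.60, k = 6.07 × 10⁻⁴ L mol⁻¹ min⁻¹)
    E + X ⇌ J + Q (K = 0.390, k = 0.00262 L mol⁻¹ min⁻¹)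
    Q ⇌ Z (K = 0.828, k = 0.0119 min⁻¹)

Beta at 3.00 h has had 6.90 M·h, between the two tie doses, and D already stands at 48.7% against G at 45.0%. A neighbour like gamma but charged with 0.66 M of X has 0.688 equiv of X to G, so X is the limiting reagent by charge there. Its dose is 3.96 M·h, below both tie doses, so I say G leads, at 63.2% on ochre's line. That neighbour ends with G ahead at 68.2%, 5 percentage points above that line, and D at 30.1%.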